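The runs are simulated for an exercise, and the scatter is random.

Slowness has two clocks here. Pairing of starting material into open dimer takes two molecules, so its time runs inverse to the charge; the step to ring does not depend on it.

- midnight: starting material 0.060 M; the very flask that is asked about, followed so far
- flask: starting material 0.060 M; time 6.0 h
midnight run (percent of the starting material charged)

| time / min | starting material / % | isomer of the product / % | open dimer / % | ring / % |
|---|---|---|---|---|
| 6.00 | 98 | 2 | 3 | 1 |
| 10.0 | 96 | 0 | 6 | 2 |
| 20.0 | 90 | 1 | 9 | 0 |
| 40.0 | 79 | 0 | 16 | 5 |
| 80.0 | 65 | 0 | 22 | 10 |

(scatter of a reading: 1.5 percentage points)
- percentages count the starting material that a species holds: one open dimer counts as two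
- what was read earlier has a scatter of 1.5 percentage points, one standard deviation
- reactions considered so far: 2 starting material <-> open dimer; starting material -> ring; ring <-> isomer of the product; ring -> over-reaction product
* the largest share of what was charged as starting material, at 6.0 h belongs to (isomer of the product / ring / open dimer / starting material)
* the largest share itself, whichever of these holds it, in percent of the starting material charged

We define the pairing time as the charge over the opening rate of dimer formation. The dimer read at 40.0 min, 16%, with the mean square of the free share over that stretch, gives 3.38 h. Asked time over pairing time is the pairing number, a Damköhler number, 1.77.

Our first extreme has no cleavage and no ring. Starting material then falls to 36.1% and open dimer reaches 63.9%, and dimer leads once the number passes one.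

Our second extreme freezes dimer share over squared free share at its last reading, 0.521. Dimer would equal starting material at a free share of 192%, above the whole charge, so starting material leads.

Uncleaved pairing predicts 26.3% dimer at 80.0 min, and 22% was read. That gap of 4.3 percentage points, against a scatter of 1.5 points, leaves room for cleavage. But dimer share over squared free share read twice as much at 80.0 min as at 40.0 min, so that ratio was still climbing, and we lean to the first extreme: open dimer largest, below its first figure.

The forecast differs: starting material, 48%, since “Dimer should therefore be equilibrated well before 6 h”.

The flask gives open dimer, 39.4%, with starting material at 32.9%.

    2 starting material ⇌ open dimer (K = 29.0 /M, k = 6.98 × 10⁻⁴ /M/s)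
    starting material → ring (k = 2.44 × 10⁻⁵ /s)
    ring ⇌ isomer of the product (K = 0.355, k = 4.24 × 10⁻⁶ /s)
    ring → over-reaction product (k = 5.18 × 10⁻⁸ /s)

This flask, with pairing number 1.77, has open dimer ahead. The neighbour charged with 0.024 M has a pairing time of 8.46 h and a pairing number of 0.709, below one. Our first extreme there gives open dimer 41.5% against starting material 58.5%. That neighbour ends with starting material holding most, 43.3%, and open dimer at 22.9%.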